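**Plan**

Locants: flavan numbering for O1–C8a; Cα is the carbinol carbon and Cβ the furan CH. Ring A is the dimethoxybenzene, ring B the pyranone of the chromanone, ring C the furan ring, ring D the carbocycle, ring E the dihydropyran.
Cuts, in retrosynthetic order: the C5 carbonyl (bis-allylic C–H oxidation); O1–C2, C3–C4 and C4–C4a of ring E (4-methoxystyrene, one CH2 unit and the C8a ketone, hetero-Diels–Alder); the aryl–C(=O) bond of ring B; Cβ–O and C8–Cα of ring C; the C8–OAr bond.
Forward: ring D is cyclohexane-1,3-dione and receives the 3,5-dimethoxyphenoxy group at C8; ring C is annulated with a 3-aryl-3-chloropyruvate; ring B is closed by Friedel–Crafts acylation; ring E and the C5 carbonyl follow.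
Enabling feature: the chromanone carbonyl links Cα to a ring A carbon that is ortho to the C8–O ether oxygen and para to a methoxy group; with CO2H on Cα and the aryloxy group on C8 cis on ring C, that carbon is the most nucleophilic one and the only one within reach.
Stereochemistry: Cα from a cinchona-catalysed aldol step, Cβ from dynamic kinetic resolution of the chloro ketone and inversion on ring closure, C8 from which of the two diastereotopic ketones closes ring C; C2 forms without control in the cycloaddition and the epimers are separated.

Key step: step 7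

Assumption: the sense of induction in step 5 is taken to be set by the catalyst pseudoenantiomer, so that one of the pair gives the (αR) series drawn.

**Route**

Step 1
Reactants: 1 cyclohexane-1,3-dione
Product: 2 2-diazocyclohexane-1,3-dione
Conditions: 4-acetamidobenzenesulfonyl azide (1.1 equiv), Et3N, MeCN, 0 → 23 °C
Reagents that add atoms: 4-acetamidobenzenesulfonyl azide, CC(=O)Nc1ccc(cc1)S(=O)(=O)N=[N+]=[N-]
Why: Regitz diazo transfer to the acidic C2 methylene of a 1,3-dione is routine and should give the stable acceptor/acceptor diazo compound.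

Step 2
Reactants: 2 2-diazocyclohexane-1,3-dione; 3 3,5-dimethoxyphenol
Product: 4 2-(3,5-dimethoxyphenoxy)-3-hydroxycyclohex-2-en-1-one
Conditions: Rh2(OAc)4 (1 mol %), 3 (1.5 equiv), PhF, 80 °C, slow addition of 2
Reagents that add atoms: none
Why: Rhodium-carbenoid O–H insertion into a phenol (oxonium ylide, then proton shift) is known for cyclic 2-diazo-1,3-diones, and slow addition with excess phenol should keep it ahead of attack on the ring carbons of the phenol.

Step 3
Reactants: 5 dichloroacetyl chloride; 6 prop-2-en-1-ol
Product: 7 prop-2-enyl dichloroacetate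
Conditions: pyridine (1.1 equiv), CH2Cl2, 0 °C
Reagents that add atoms: none
Why: Acylation of a primary alcohol by an acid chloride is reliable, and the allyl ester is chosen because it can later be cleaved at the O–allyl bond without acid or base.

Step 4
Reactants: 7 prop-2-enyl dichloroacetate; 8 4-methoxybenzaldehyde
Product: 10 prop-2-enyl 3-chloro-3-(4-methoxyphenyl)-2-oxopropanoate (racemic), via chloro epoxide 9 (not isolated)
Conditions: KOtBu (1.1 equiv), THF, −78 → 23 °C
Reagents that add atoms: none
Why: Darzens condensation of a dichloroacetate gives the 2-chloroglycidic ester, which on warming opens at the p-anisyl carbon and returns chloride there, a known one-flask entry to 3-aryl-3-chloropyruvates.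

Step 5
Reactants: 4 2-(3,5-dimethoxyphenoxy)-3-hydroxycyclohex-2-en-1-one; 10 prop-2-enyl 3-chloro-3-(4-methoxyphenyl)-2-oxopropanoate
Product: 12 prop-2-enyl (2S,3R,3aS)-3a-(3,5-dimethoxyphenoxy)-3-hydroxy-2-(4-methoxyphenyl)-4-oxo-2,3,3a,4,5,6-hexahydro-1-benzofuran-3-carboxylate, via chlorohydrin aldol adduct 11 (not isolated)
Conditions: (DHQD)2PYR or (DHQ)2PYR (10 mol %, using the pseudoenantiomer that gives 12), 1,8-bis(dimethylamino)naphthalene (1.2 equiv), THF, −78 °C; then AgOTf (1.2 equiv), −78 → 0 °C
Reagents that add atoms: none
Why: Proposed new method: the ammonium enolate of 4 should add through C8 to the ketone of 10 under control of the bis-cinchona catalyst and anti to the C–Cl bond (polar Felkin–Anh), while the base keeps 10 racemising so that a single chlorohydrin 11 accumulates (dynamic kinetic resolution); silver triflate then ionises the p-anisyl-activated C–Cl bond and one of the two diastereotopic ring carbonyl oxygens closes ring C at Cβ with inversion (5-exo-tet), the oxocarbenium ion losing H6 to give the enol ether, which fixes C8 with the ester cis to the small aryloxy group and the hydroxyl cis to the remaining ketone, the aryl group ending trans to the ester whether closure is concerted or passes through the benzylic cation; the closest known reaction is the cinchona-catalysed interrupted Feist–Benary reaction of cyclohexane-1,3-dione with 3-substituted bromopyruvates, from which this differs in that C8 is quaternary and closure runs through the distal carbonyl.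

Step 6
Reactants: 12 allyl ester
Product: 13 (2S,3R,3aS)-3a-(3,5-dimethoxyphenoxy)-3-hydroxy-2-(4-methoxyphenyl)-4-oxo-2,3,3a,4,5,6-hexahydro-1-benzofuran-3-carboxylic acid
Conditions: Pd(PPh3)4 (5 mol %), morpholine (5 equiv), THF, 23 °C; pH 4 buffer on work-up
Reagents that add atoms: none
Why: Tsuji–Trost deallylation by zerovalent palladium cleaves the O–allyl bond of the hindered ester under neutral conditions, so the β-hydroxy ketone is not exposed to hydroxide (retro-aldol) and the enol ether is not exposed to strong acid.

Step 7
Reactants: 13 bicyclic hydroxy acid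
Product: 15 (8S,αR,βS)-tetracyclic 5-deoxo chromanone (rings A–D; C8a ketone; C6=C7 enol ether), via mixed trifluoroacetic anhydride 14 (not isolated)
Conditions: (CF3CO)2O (1.5 equiv), CH2Cl2, −20 → 0 °C; aq. NaHCO3
Reagents that add atoms: none
Why: Trifluoroacetic anhydride converts the acid into mixed anhydride 14, whose acyl carbon is attacked by the ring A carbon ortho to the C8–O ether oxygen and para to a methoxy group, and the arenium ion loses a proton to give the 2-oxy-4,6-dimethoxyaryl ketone. The closest known reaction is the anhydride-mediated intramolecular Friedel–Crafts acylation of aryloxy acids onto phloroglucinol ethers used for chromanones and xanthones. Ring B closes in the 6-exo-trig mode, which is possible because the carboxyl group on Cα and the aryloxy group on C8 are cis on ring C. No stereocenter is formed and the three existing ones are untouched, since Cα carries no hydrogen and the C8–O bond, at a tertiary ether next to a ketone and not yet part of a dienone, should not ionise in the trifluoroacetic acid set free. The selectivity needed is regiochemical on the arene and is secured by symmetry (the two ortho carbons are equivalent) and by ring size (the carbon between the methoxy groups cannot reach); competing trifluoroacetylation of the C6=C7 enol ether is held back by intramolecularity, near-stoichiometric anhydride and low temperature.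

Step 8
Reactants: 15 tetracyclic chromanone
Product: 16 C4a-(dimethylaminomethyl) ketone (C4a epimers)
Conditions: LiN(SiMe3)2 (2.2 equiv), THF, −78 °C; Me2N=CH2+ I− (1.5 equiv), −78 → −20 °C; aq. NH4Cl
Reagents that add atoms: N,N-dimethylmethyleneiminium iodide (Eschenmoser's salt), C=[N+](C)C.[I-]
Why: Mannich reaction of the lithium enolate, for which C4a is the only enolisable position (C8 is quaternary and the chromanone ketone has no α-hydrogen), with the second equivalent of base taking the tertiary hydroxyl and the low temperature keeping the enol ether inert towards the iminium ion; the C4a configuration is lost in step 9.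

Step 9
Reactants: 16 Mannich base; 17 4-methoxystyrene
Product: 20 (2R,8S,αR,βS)-5-deoxo pentacycle (target lacking the C5 carbonyl), via ammonium iodide 18 (not isolated), via methylene ketone 19 (not isolated)
Conditions: MeI (5 equiv), CH2Cl2, 23 °C; evaporate; 17 (10 equiv), NaHCO3, BHT (cat.), ClCH2CH2Cl, 70 °C; chromatographic removal of the C2 epimer
Reagents that add atoms: none
Why: Quaternisation and mild-base elimination release the s-cis-locked α-methylene ketone 19 in the presence of excess styrene, with which it should react as a 1-oxadiene in an inverse-electron-demand hetero-Diels–Alder reaction (oxygen to the benzylic carbon) to close ring E; no facial control at C2 is claimed, so both epimers are expected and are separated as diastereomers.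

Step 10
Reactants: 20 5-deoxo pentacycle
Product: 21 target compound CNP0251458.1, (2R,8S,αR,βS)
Conditions: Rh2(cap)4 (1 mol %; cap = caprolactamate), t-BuOOH (70 % in water, 5 equiv), NaHCO3, ClCH2CH2Cl, 23 → 40 °C
Reagents that add atoms: tert-butyl hydroperoxide, CC(C)(C)OO
Why: The C5 methylene lies between the β-carbons of two enol ethers and holds the weakest C–H bonds, so tert-butylperoxyl radical abstraction and collapse of the C5 peroxide (Kharasch-type allylic oxidation, as known for 1-alkoxycyclohexa-1,4-dienes going to cross-conjugated dienones) should give the doubly vinylogous ester, which is deactivated towards further oxidation.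

**Compound list**

1 | cyclohexane-1,3-dione | O=C1CCCC(=O)C1 | starting material
2 | 2-diazocyclohexane-1,3-dione | O=C1CCCC(=O)C1=[N+]=[N-] | intermediate
3 | 3,5-dimethoxyphenol | COc1cc(O)cc(OC)c1 | starting material
4 | 2-(3,5-dimethoxyphenoxy)-3-hydroxycyclohex-2-en-1-one (enol form of the 2-aryloxy dione) | O=C1CCCC(O)=C1Oc1cc(OC)cc(OC)c1 | intermediate
5 | dichloroacetyl chloride | ClC(Cl)C(Cl)=O | starting material
6 | prop-2-en-1-ol | OCC=C | starting material
7 | prop-2-enyl dichloroacetate | C=CCOC(=O)C(Cl)Cl | intermediate
8 | 4-methoxybenzaldehyde | COc1ccc(C=O)cc1 | starting material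
9 | prop-2-enyl 2-chloro-3-(4-methoxyphenyl)oxirane-2-carboxylate (racemic) | C=CCOC(=O)C1(Cl)OC1c1ccc(OC)cc1 | intermediate (not isolated)
10 | prop-2-enyl 3-chloro-3-(4-methoxyphenyl)-2-oxopropanoate (racemic, labile at Cβ) | C=CCOC(=O)C(=O)C(Cl)c1ccc(OC)cc1 | intermediate
11 | prop-2-enyl (2R,3R)-3-chloro-2-[1-(3,5-dimethoxyphenoxy)-2,6-dioxocyclohexyl]-2-hydroxy-3-(4-methoxyphenyl)propanoate | O=C1CCCC(=O)C1(Oc1cc(OC)cc(OC)c1)[C@@](O)(C(=O)OCC=C)[C@H](Cl)c1ccc(OC)cc1 | intermediate (not isolated)
12 | prop-2-enyl (2S,3R,3aS)-3a-(3,5-dimethoxyphenoxy)-3-hydroxy-2-(4-methoxyphenyl)-4-oxo-2,3,3a,4,5,6-hexahydro-1-benzofuran-3-carboxylate (aryl and hydroxyl cis; ester and aryloxy cis) | O=C1CCC=C2O[C@@H](c3ccc(OC)cc3)[C@](O)(C(=O)OCC=C)[C@@]12Oc1cc(OC)cc(OC)c1 | intermediate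
13 | (2S,3R,3aS)-3a-(3,5-dimethoxyphenoxy)-3-hydroxy-2-(4-methoxyphenyl)-4-oxo-2,3,3a,4,5,6-hexahydro-1-benzofuran-3-carboxylic acid (precursor of the key step) | O=C1CCC=C2O[C@@H](c3ccc(OC)cc3)[C@](O)(C(=O)O)[C@@]12Oc1cc(OC)cc(OC)c1 | intermediate
14 | mixed anhydride of 13 with trifluoroacetic acid | O=C1CCC=C2O[C@@H](c3ccc(OC)cc3)[C@](O)(C(=O)OC(=O)C(F)(F)F)[C@@]12Oc1cc(OC)cc(OC)c1 | intermediate (not isolated)
15 | (8S,αR,βS)-tetracyclic chromanone: rings A–D of the target with a C8a ketone, C4a and C5 methylenes and the C6=C7 enol ether (product of the key step) | O=C1CCC=C2O[C@@H](c3ccc(OC)cc3)[C@]3(O)C(=O)c4c(OC)cc(OC)cc4O[C@]123 | intermediate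
16 | C4a-(dimethylaminomethyl) derivative of 15 (C4a epimers) | O=C1C(CN(C)C)CC=C2O[C@@H](c3ccc(OC)cc3)[C@]3(O)C(=O)c4c(OC)cc(OC)cc4O[C@]123 | intermediate
17 | 4-methoxystyrene | C=Cc1ccc(OC)cc1 | starting material
18 | C4a-(trimethylammoniomethyl) iodide of 15 | O=C1C(C[N+](C)(C)C)CC=C2O[C@@H](c3ccc(OC)cc3)[C@]3(O)C(=O)c4c(OC)cc(OC)cc4O[C@]123.[I-] | intermediate (not isolated)
19 | C4a-methylene ketone derived from 15 | O=C1C(=C)CC=C2O[C@@H](c3ccc(OC)cc3)[C@]3(O)C(=O)c4c(OC)cc(OC)cc4O[C@]123 | intermediate (not isolated)
20 | (2R,8S,αR,βS)-5-deoxo pentacycle: the target with CH2 at C5 | COc1ccc([C@H]2CCC3=C(O2)[C@]24Oc5cc(OC)cc(OC)c5C(=O)[C@@]2(O)[C@H](c2ccc(OC)cc2)OC4=CC3)cc1 | intermediate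
21 | CNP0251458.1, (2R,8S,αR,βS) | COc1ccc([C@H]2CCC3=C(O2)[C@]24Oc5cc(OC)cc(OC)c5C(=O)[C@@]2(O)[C@H](c2ccc(OC)cc2)OC4=CC3=O)cc1 | target

**Step count and risks**

Total: 10 steps. Longest linear sequence: 8 steps (steps 1, 2, 5–10; the branch through steps 3 and 4 is equally long).

Step 5 (proposed new method). Retro-aldol cleavage of the congested adduct may outrun ring closure, the free carbinol may close onto the benzylic carbon to give the glycidic ester instead of ring C, and enantio-induction on a 2-substituted dione may be poor; a C8 epimer, if formed, cannot close ring B in step 7. The fallback uses known steps, sets out from 4 and 10 and comes back at 13. Silylation of 4 (Me3SiCl, Et3N) gives the enol silane 2-(3,5-dimethoxyphenoxy)-3-(trimethylsilyloxy)cyclohex-2-en-1-one F1. Mukaiyama aldol addition of F1 to 10 under Tf2NH catalysis with silyl transfer gives the racemic O-trimethylsilyl chlorohydrin F2 in the polar Felkin–Anh sense. With the carbinol capped, neither retro-aldol nor epoxide formation is open, and KN(SiMe3)2 forms the distal ketone enolate, which O-alkylates at Cβ with inversion (5-exo-tet; C-alkylation would be 5-enolendo and is disfavoured by Baldwin's rules) to the racemic trimethylsilyl ether of the bicyclic ester F3. Pd(PPh3)4/morpholine followed by citric acid in methanol removes the allyl and silyl groups to give racemic 13, which is resolved by crystallisation of the 1-phenylethylammonium salt F4 (from the appropriate amine enantiomer) and returned as 13 on acidification.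

Step 9. The transient methylene ketone may dimerise or react too slowly with a styrene, and there is no facial bias at C2. The fallback sets out from 16 and comes back at 20 with C2 under reagent control. The methiodide of 16 is eliminated with NaHCO3 in the presence of the enamine 4-[1-(4-methoxyphenyl)ethenyl]morpholine F5 (from 4′-methoxyacetophenone, morpholine and TiCl4). Stork enamine Michael addition to the methylene ketone and hydrolysis give the 1,5-diketone F6. Noyori transfer hydrogenation with RuCl[(R,R)-TsDPEN](p-cymene) in HCO2H/Et3N reduces only the p-anisyl ketone and gives the (R)-carbinol F7. PPTS with 4 Å sieves in benzene closes ring E by lactol formation and dehydration with the C2–O bond intact, giving 20.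

Step 10. Radical oxidation may attack the enol ether double bonds, the benzylic C2–H and Cβ–H bonds or, after the ketone has formed, C4. The fallback sets out from 20 and comes back at 21 by an ionic path. DDQ in wet dioxane abstracts hydride from C5, and water captures the dioxy-stabilised pentadienyl cation to give the C5 carbinol F8 (C5 epimers), which MnO2 oxidises as a doubly allylic alcohol to 21.

**Further compounds**

F1 | step 5 | 2-(3,5-dimethoxyphenoxy)-3-(trimethylsilyloxy)cyclohex-2-en-1-one | O=C1CCCC(O[Si](C)(C)C)=C1Oc1cc(OC)cc(OC)c1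
F2 | step 5 | prop-2-enyl 3-chloro-2-[1-(3,5-dimethoxyphenoxy)-2,6-dioxocyclohexyl]-3-(4-methoxyphenyl)-2-(trimethylsilyloxy)propanoate (racemic, drawn as the (2R,3R) enantiomer) | O=C1CCCC(=O)C1(Oc1cc(OC)cc(OC)c1)[C@@](O[Si](C)(C)C)(C(=O)OCC=C)[C@H](Cl)c1ccc(OC)cc1
F3 | step 5 | trimethylsilyl ether of 12 (racemic, drawn as the enantiomer of the main series) | O=C1CCC=C2O[C@@H](c3ccc(OC)cc3)[C@](O[Si](C)(C)C)(C(=O)OCC=C)[C@@]12Oc1cc(OC)cc(OC)c1
F4 | step 5 | 1-phenylethylammonium salt of 13 (the structure does not show the hand of the amine) | O=C1CCC=C2O[C@@H](c3ccc(OC)cc3)[C@](O)(C(=O)[O-])[C@@]12Oc1cc(OC)cc(OC)c1.CC([NH3+])c1ccccc1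
F5 | step 9 | 4-[1-(4-methoxyphenyl)ethenyl]morpholine | C=C(N1CCOCC1)c1ccc(OC)cc1
F6 | step 9 | C4a-[3-(4-methoxyphenyl)-3-oxopropyl] derivative of 15 (C4a epimers) | O=C1C(CCC(=O)c5ccc(OC)cc5)CC=C2O[C@@H](c3ccc(OC)cc3)[C@]3(O)C(=O)c4c(OC)cc(OC)cc4O[C@]123
F7 | step 9 | C4a-[(3R)-3-hydroxy-3-(4-methoxyphenyl)propyl] derivative of 15 (C4a epimers) | O=C1C(CC[C@@H](O)c5ccc(OC)cc5)CC=C2O[C@@H](c3ccc(OC)cc3)[C@]3(O)C(=O)c4c(OC)cc(OC)cc4O[C@]123
F8 | step 10 | 5-hydroxy derivative of 20 (C5 epimers) | COc1ccc([C@H]2CCC3=C(O2)[C@]24Oc5cc(OC)cc(OC)c5C(=O)[C@@]2(O)[C@H](c2ccc(OC)cc2)OC4=CC3O)cc1
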